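**Retrosynthetic overview** (backbone carbons use tetralone numbering: C1 = C=O, C2/C3 = CHMe, C4 = CHAr)

1. Both benzene rings come intact from catechol (1): one methylation gives guaiacol (2, ring A) and veratrole (3, pendant ring).
2. Key disconnection C2–C3 (the lignan 8–8' bond): the α-keto radical from bromoketone 6 (made from 2 via acetate 4 and acid chloride 5) adds to the chiral enamine of propanal (7), giving keto-aldehyde 8 and setting C3 under catalyst control.
3. C4–aryl: the Grignard reagent from 4-bromoveratrole (9) adds to the aldehyde of 8, giving carbinol 10.
4. C4–C4a: cationic cyclisation of 10 onto ring A gives tetralone 11. This is the only ring built, and it is closed last; C3 directs C4 trans.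
5. C2: kinetic protonation of the enolate of 11 gives the 2,3-cis target 12.

Assumptions (one line each):
- The target SMILES corresponds to (2S,3S,4R): 2-Me/3-Me cis, 3-Me/4-Ar trans.
- The (2R,5S)-imidazolidinone directs Si-face attack on the enamine (giving the R aldehyde), as in its known aldehyde α-alkylations; if the sense were opposite, its enantiomer would be used.
- Step 1 is counted once, because both products are isolated from the same flask by base extraction.

**Route**

Step 1
Reactants: 1 catechol
Product: 2 guaiacol (2-methoxyphenol) and 3 veratrole (1,2-dimethoxybenzene), both kept
Conditions: MeI (1.4 equiv), K2CO3, acetone, reflux; partition Et2O / 2 M NaOH (3 in the organic layer; 2 recovered from the aqueous layer on acidification)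
Reagents that add atoms: iodomethane, CI
Why: Williamson O-methylation with sub-stoichiometric MeI gives a roughly statistical mono/di-ether mixture that separates by acidity, so one operation supplies both rings; no stereocenter.

Step 2
Reactants: 2 guaiacol
Product: 4 2-methoxyphenyl acetate
Conditions: Ac2O, pyridine, DMAP (cat.), CH2Cl2, rt
Reagents that add atoms: acetic anhydride, CC(=O)OC(C)=O
Why: O-acetylation turns the OH into a weak donor (temporary protecting group), so that OMe alone directs the next electrophilic substitution.

Step 3
Reactants: 4 2-methoxyphenyl acetate; 5 2-bromopropanoyl chloride (racemic)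
Product: 6 2-bromo-1-(3-hydroxy-4-methoxyphenyl)propan-1-one (racemic)
Conditions: AlCl3 (2.5 equiv), CH2Cl2, 0 °C → rt; then MeOH, HCl (cat.), 40 °C during work-up (acetate removed)
Reagents that add atoms: none (5 is a reactant)
Why: Friedel–Crafts acylation goes para to OMe because the acetoxy group is the weaker director, and acidic methanolysis frees the phenol without exposing the α-bromoketone to base; the CHBr centre is racemic but becomes a planar radical next.

Step 4 (key step)
Reactants: 6 bromoketone; 7 propanal (3 equiv)
Product: 8 (2R)-4-(3-hydroxy-4-methoxyphenyl)-2,3-dimethyl-4-oxobutanal, mixture of epimers at C3 of the butanal (the carbon α to the ketone)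
Conditions: Ru(bpy)3Cl2 (1 mol%), (2R,5S)-2-tert-butyl-3,5-dimethylimidazolidin-4-one·TfOH (20 mol%), 2,6-lutidine (2 equiv), DMF, blue LED, 23 °C; cold neutral work-up, used at once
Reagents that add atoms: none (7 is a reactant)
Why: Proposed new method: photoredox organocatalytic α-alkylation of an aldehyde, extended to a secondary α-bromo aryl ketone bearing a free phenol. Ru(I) reduces the C–Br bond to an electrophilic α-keto radical, which adds to the Si face of the (E)-enamine of propanal (the catalyst's C5 methyl blocks the Re face). This sets the methyl-bearing carbon that becomes C3 of the target; the α-amino radical is then oxidised to the iminium and hydrolysed. The closest known reaction is the same coupling with phenacyl bromides. The ketone-α centre forms unselectively and is corrected in Step 8. The neutral phenol should be tolerated because lutidine cannot deprotonate it in DMF and DMF hydrogen-bonding slows O–H abstraction.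

Step 5
Reactants: 3 veratrole
Product: 9 4-bromo-1,2-dimethoxybenzene
Conditions: NBS (1.05 equiv), MeCN, 0 °C → rt
Reagents that add atoms: N-bromosuccinimide, O=C1CCC(=O)N1Br
Why: Electrophilic aromatic bromination occurs para to a methoxy group, giving the handle for the aryl nucleophile.

Step 6
Reactants: 8 keto-aldehyde; 9 aryl bromide (as its Grignard reagent, 2.3 equiv)
Product: 10 (3R)-4-(3,4-dimethoxyphenyl)-4-hydroxy-1-(3-hydroxy-4-methoxyphenyl)-2,3-dimethylbutan-1-one, mixture at C2 and C4 (may exist partly as the cyclic hemiketal)
Conditions: 9, Mg, THF → ArMgBr; add to 8, THF, −78 °C; aq. NH4Cl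
Reagents that add atoms: none (9 is a reactant)
Why: Chemoselective Grignard 1,2-addition to the aldehyde: the first equivalent deprotonates the phenol, and the hindered, electron-rich aryl ketone does not react at −78 °C. After this step the catalyst-set centre is no longer α to a carbonyl, and the carbinol configuration is irrelevant because it is ionised next.

Step 7
Reactants: 10 carbinol
Product: 11 (3S,4R)-4-(3,4-dimethoxyphenyl)-7-hydroxy-6-methoxy-2,3-dimethyl-3,4-dihydronaphthalen-1(2H)-one, mixture of C2 epimers
Conditions: TFA (10 equiv), CH2Cl2 (0.02 M), 0 °C → rt
Reagents that add atoms: none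
Why: Intramolecular Friedel–Crafts alkylation: the 3,4-dimethoxybenzylic cation is attacked by ring A at the position para to the free OH (ortho to the ketone; the alternative site between OH and C=O is hindered). Attack anti to the C3 methyl in a chair-like transition state gives the 3,4-trans (4R) product; C2 equilibrates under the acid.

Step 8
Reactants: 11 tetralone (C2 mixture)
Product: 12 schisandrone, (2S,3S,4R)-4-(3,4-dimethoxyphenyl)-7-hydroxy-6-methoxy-2,3-dimethyl-3,4-dihydronaphthalen-1(2H)-one
Conditions: LDA (2.5 equiv), THF, −78 °C; then 2,6-di-tert-butyl-4-methylphenol (3 equiv) in THF, −78 °C; cold AcOH/pH 7 buffer work-up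
Reagents that add atoms: none
Why: Kinetic enolate protonation: in the phenoxide–enolate the 3-Me and 4-aryl are trans-diaxial, and the bulky proton donor approaches C2 anti to the adjacent pseudoaxial 3-Me, leaving the 2-Me cis to the 3-Me (2S); only C2 is enolisable and the work-up avoids base.

**Compound list**

1 | catechol | Oc1ccccc1O | starting material
2 | guaiacol (2-methoxyphenol) | COc1ccccc1O | intermediate
3 | veratrole (1,2-dimethoxybenzene) | COc1ccccc1OC | intermediate
4 | 2-methoxyphenyl acetate | COc1ccccc1OC(C)=O | intermediate
5 | 2-bromopropanoyl chloride (racemic) | CC(Br)C(Cl)=O | starting material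
6 | 2-bromo-1-(3-hydroxy-4-methoxyphenyl)propan-1-one (racemic) | CC(Br)C(=O)c1ccc(OC)c(O)c1 | intermediate
7 | propanal | CCC=O | starting material
8 | (2R)-4-(3-hydroxy-4-methoxyphenyl)-2,3-dimethyl-4-oxobutanal (C3 epimers) | O=C[C@H](C)C(C)C(=O)c1ccc(OC)c(O)c1 | intermediate
9 | 4-bromo-1,2-dimethoxybenzene | COc1ccc(Br)cc1OC | intermediate
10 | (3R)-4-(3,4-dimethoxyphenyl)-4-hydroxy-1-(3-hydroxy-4-methoxyphenyl)-2,3-dimethylbutan-1-one (C2/C4 mixture) | COc1ccc(cc1OC)C(O)[C@H](C)C(C)C(=O)c1ccc(OC)c(O)c1 | intermediate
11 | (3S,4R)-4-(3,4-dimethoxyphenyl)-7-hydroxy-6-methoxy-2,3-dimethyl-3,4-dihydronaphthalen-1(2H)-one (C2 epimers) | COc1cc2c(cc1O)C(=O)C(C)[C@@H](C)[C@@H]2c1ccc(OC)c(OC)c1 | intermediate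
12 | schisandrone, (2S,3S,4R) | COc1cc2c(cc1O)C(=O)[C@@H](C)[C@@H](C)[C@@H]2c1ccc(OC)c(OC)c1 | target

**Totals**

Total steps: 8 (9 if the divergent methylation in Step 1 is counted once per product).
Longest linear sequence: 7 (1 → 2 → 4 → 6 → 8 → 10 → 11 → 12).

**Three steps most likely to fail, with fallbacks**

1. Step 4 (radical coupling). The secondary, more hindered α-keto radical and the free phenol are outside the established scope, so yield or ee may be low. Fallback: reverse the polarity of the radical event. Convert the debrominated ketone to its bis-TBS derivative (aryl silyl ether plus silyl enol ether) and couple it with propanal by oxidative enamine radical-cation (SOMO) catalysis with the same imidazolidinone and CAN, so the chiral radical cation adds to the enolsilane.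

2. Step 7 (cationic ring closure ortho to the ketone). The ring position is deactivated by the acyl group, so the cation may instead lose the C3 proton to give the styrene, which would erode the C3 stereocentre, or it may oligomerise through the veratryl ring. Fallback: close the same bond homolytically. Convert the carbinol of 10 to the benzylic chloride and generate the benzylic radical (photoredox or Ni reductive conditions), which adds to the position ortho to the ketone in a polarity-matched homolytic aromatic substitution without a cation next to C3.

3. Step 8 (kinetic protonation to the 2,3-cis isomer). The pseudoaxial C4 aryl group sits on the face the proton must use, so selectivity may be modest, and the cis ketone can epimerise on handling. Fallback: build C2 by hydrogenation instead. Run Steps 3–7 with bromoacetyl chloride (giving the 2-unsubstituted tetralone), then α-methylenate (Eschenmoser salt) and hydrogenate the exocyclic alkene over Pd/C, which delivers hydrogen anti to the 3-Me and gives the 2,3-cis methyl directly.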